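**Retrosynthetic overview**

- The strategy rests on one feature: in the 2,5-cis oxolane (O, C1, C14, C13, C12) the C1–C2 bond and the C12–C11 bond lie on the same face, so the oxygen on C11 can be tied back to C1 as a 2,7-dioxabicyclo[2.2.1]heptane ketal and that C1–O11 bond then exchanged for C1–C2 with retention. Numbering: C1 oxolane carbon with isopropyl, C2=C3 alkene, C4 carbinol, C5 CH2, C6 ketone, C8 CH–CH3, C11 CH–OAc, C12 oxolane carbon with methyl, C13/C14 oxolane CH2.
- Late disconnections: C6 ketone from a 1,3-dithiane and the C11 acetate; E-C2=C3 from a 14-membered cycloalkyne; the macrocycle by ring-closing alkyne metathesis at C2≡C3; C5–C6 by opening (S)-2-methyl-2-(prop-1-ynyl)oxirane (from (S)-2-methylglycidol) with the C6 lithiodithiane.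
- Key disconnection: C1–C2, by opening the bicyclic ketal with dimethyl(1-propynyl)alane. The ketal comes from the Shi epoxide of an E-alkene built from (S)-citronellal (C6–C13) and 3-methyl-2-butanone (C14, C1, isopropyl).
- Ring order: oxolane first (C12–O closed by the ketone oxygen on the epoxide, held as the bicyclic ketal, released in the key step); 14-membered carbocycle second (alkyne metathesis); the alkyne is then reduced to the E-alkene.

Key step: step 7

Remark on the chemistry: the D-fructose-derived epoxidation ketone is assumed to attack the E-C11=C12 alkene on the face it attacks in other E-trisubstituted alkenes, which gives the (11R,12R)-epoxide; the Payne rearrangement of 2-methylglycidol is degenerate (it returns the same enantiomer), so aqueous base is avoided in steps 11–13 only because of epoxide hydrolysis and loss of volatile material.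

**Route**

Step 1
Reactants: 1 (S)-citronellal
Product: 2 2-[(2S)-2,6-dimethylhept-5-en-1-yl]-1,3-dioxolane
Conditions: ethylene glycol, PPTS (cat.), benzene, reflux, Dean–Stark
Reagents that add atoms: ethylene glycol, OCCO
Why: Acid-catalysed acetalisation driven by azeotropic removal of water; the weak acid keeps the carbonyl-ene cyclisation of citronellal in check and C8 is untouched.

Step 2
Reactants: 2 dioxolane of (S)-citronellal
Product: 4 (2E,6S)-7-(1,3-dioxolan-2-yl)-2,6-dimethylhept-2-en-1-ol, via E-enal 3 (not isolated)
Conditions: SeO2 (cat.), t-BuOOH, salicylic acid (cat.), CH2Cl2, rt; then NaBH4, MeOH, 0 °C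
Reagents that add atoms: SeO2 (oxygen carrier), O=[Se]=O; tert-butyl hydroperoxide (terminal oxidant), CC(C)(C)OO
Why: Catalytic SeO2 allylic oxidation (ene reaction then [2,3]-sigmatropic shift) hydroxylates the E-methyl group of the trisubstituted alkene with the E-geometry kept, and borohydride returns the over-oxidised enal 3 to the alcohol.

Step 3
Reactants: 4 E-allylic alcohol
Product: 6 2-[(2S,5E)-7-bromo-2,6-dimethylhept-5-en-1-yl]-1,3-dioxolane, via allylic mesylate 5 (not isolated)
Conditions: MsCl, Et3N, THF, −40 °C; then LiBr, THF, 0 °C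
Reagents that add atoms: lithium bromide, [Li+].[Br-]
Why: Mesylation followed by SN2 displacement with bromide (Finkelstein-type) at the primary allylic carbon, cold and non-acidic so that neither allylic transposition nor acetal loss should occur.

Step 4
Reactants: 6 E-allylic bromide; 7 3-methyl-2-butanone
Product: 9 (6E,10S)-11-(1,3-dioxolan-2-yl)-2,6,10-trimethylundec-6-en-3-one (E-C11=C12 isopropyl ketone), via lithium enolate 8 (not isolated)
Conditions: 7, LiN(i-Pr)2, THF, −78 °C; then 6, DMPU, −78 → −20 °C
Reagents that add atoms: none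
Why: Kinetic deprotonation at −78 °C gives the methyl-side lithium enolate, which is C-alkylated by the primary allylic bromide in an SN2 enolate alkylation that leaves the E-alkene untouched.

Step 5
Reactants: 9 E-unsaturated isopropyl ketone
Product: 10 (8S,11R,12R)-epoxy ketone: 1-[(2R,3R)-3-[(3S)-4-(1,3-dioxolan-2-yl)-3-methylbutyl]-2-methyloxiran-2-yl]-4-methylpentan-3-one
Conditions: 1,2:4,5-di-O-isopropylidene-β-D-erythro-2,3-hexodiulo-2,6-pyranose (D-fructose-derived ketone, 30 mol%), KHSO5 (as 2KHSO5·KHSO4·K2SO4), K2CO3, Bu4NHSO4, MeCN/dimethoxymethane/aq. Na2B4O7 buffer (pH 10.5), 0 °C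
Reagents that add atoms: potassium peroxymonosulfate, [K+].[O-]S(=O)(=O)OO
Why: Shi asymmetric epoxidation through the chiral dioxirane and a spiro transition state: the catalyst selects the alkene face and sets C11 and C12 together as (11R,12R), while the unactivated dialkyl ketone and the acetal are inert at pH 10.5.

Step 6
Reactants: 10 (11R,12R)-epoxy ketone
Product: 11 bicyclic ketal (1S,3R,4S)-3-[(3S)-4-(1,3-dioxolan-2-yl)-3-methylbutyl]-4-methyl-1-(propan-2-yl)-2,7-dioxabicyclo[2.2.1]heptane (ring C1 = route C1, ring C3 = route C11, ring C4 = route C12)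
Conditions: CSA (5 mol%), 4 Å MS, CH2Cl2, 0 °C; Et3N quench
Reagents that add atoms: none
Why: Acid-catalysed isomerisation of a γ,δ-epoxy ketone to a bicyclic ketal: the carbonyl oxygen opens the activated epoxide 5-exo at the tertiary C12 with inversion (closing the oxolane and making C12 S), and O11, with C11 untouched, then adds to the oxocarbenium carbon C1, whose configuration the bicycle dictates.

Step 7
Reactants: 11 bicyclic ketal; 12 propyne
Product: 15 2,5-cis oxolane alcohol (1S,8S,11R,12S) bearing 1-propynyl and isopropyl on C1 with free C11–OH and C6 dioxolane, via 1-propynyllithium 13 (not isolated), via dimethyl(1-propynyl)alane 14 (not isolated)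
Conditions: 12, n-BuLi, toluene, −78 → 0 °C; Me2AlCl (hexane), 0 °C; then 11, toluene, −78 → −20 °C; aq. KNaC4H4O6 (potassium sodium tartrate)
Reagents that add atoms: none
Why: Proposed new method: the Lewis acidic alane binds the more exposed O11 (on a secondary carbon, whereas O12 sits between two fully substituted carbons), strain release in the [2.2.1] ketal drives heterolysis of C1–O11 to a tertiary oxolanyl oxocarbenium ion paired with the O11-bound alkynylaluminate, and the aluminate then passes its propynyl group to C1 on the face O11 has just left, forming C1–C2. The closest known reaction type is the retentive opening of 6,8-dioxabicyclo[3.2.1]octane ketals and 1,6-anhydro sugars by organoaluminium reagents to cis-2,6-disubstituted oxanes, here extended to a 2,7-dioxabicyclo[2.2.1]heptane and a fully substituted ketal carbon. No ring closes in this step: the oxolane, closed 5-exo-tet at C12 in step 6, is only released from the bicycle, and the 14-membered ring follows in step 15. The new stereocentre C1 (S) is controlled by the bicyclic template, which fixes O11 on the C11 face of the oxolane, together with intramolecular alkynyl delivery from that face, which is retention and gives the 2,5-cis oxolane. The step needs C1–O11 rather than C1–O12 cleavage (secured by the site of aluminium binding and by the five-membered cyclic cation that results), alkynyl rather than methyl transfer (sp ligands leave aluminium in preference to methyl) and survival of the C6 dioxolane (an unstrained aldehyde acetal that should not ionise between −78 and −20 °C).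

Step 8
Reactants: 15 2,5-cis oxolane alcohol
Product: 16 hydroxy aldehyde (3S,6R)-6-hydroxy-3-methyl-6-[(2S,5S)-2-methyl-5-(propan-2-yl)-5-(prop-1-yn-1-yl)oxolan-2-yl]hexanal
Conditions: 1 M HCl, THF, rt
Reagents that add atoms: water, O
Why: Acid-catalysed acetal hydrolysis; the oxolane ether, the alkyne and the stereocentres (none α to the new aldehyde) are stable to dilute aqueous acid.

Step 9
Reactants: 16 hydroxy aldehyde
Product: 17 C6 1,3-dithiane (1S,8S,11R,12S) with free C11–OH
Conditions: HS(CH2)3SH, BF3·OEt2 (0.2 equiv), CH2Cl2, −40 °C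
Reagents that add atoms: 1,3-propanedithiol, SCCCS
Why: Lewis acid-catalysed dithioacetalisation of the aldehyde, fast at low temperature, so that the tertiary propargylic ether of the oxolane should not ionise.

Step 10
Reactants: 17 hydroxy dithiane
Product: 18 C11 triethylsilyl ether of the dithiane
Conditions: Et3SiOTf, 2,6-lutidine, CH2Cl2, −78 °C
Reagents that add atoms: triethylsilyl triflate, CC[Si](CC)(CC)OS(=O)(=O)C(F)(F)F
Why: Silyl triflate silylation of the hindered secondary C11 alcohol removes the only acidic proton before the dithiane is lithiated.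

Step 11
Reactants: 19 (S)-2-methylglycidol
Product: 20 (2R)-2-methyloxirane-2-carbaldehyde
Conditions: Dess–Martin periodinane, NaHCO3, CH2Cl2, 0 °C → rt; filtered and used as a solution
Reagents that add atoms: none
Why: Dess–Martin oxidation of the primary alcohol under buffered, non-aqueous conditions; no bond to the quaternary epoxide carbon is made or broken, and the volatile, water-soluble aldehyde is used at once.

Step 12
Reactants: 20 epoxy aldehyde
Product: 21 (2S)-2-ethynyl-2-methyloxirane
Conditions: dimethyl (1-diazo-2-oxopropyl)phosphonate, K2CO3, MeOH, 0 °C → rt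
Reagents that add atoms: dimethyl (1-diazo-2-oxopropyl)phosphonate, CC(=O)C(=[N+]=[N-])P(=O)(OC)OC
Why: Ohira–Bestmann (Seyferth–Gilbert) homologation: the diazophosphonate anion formed by methanolysis converts the aldehyde into the terminal alkyne through a diazoalkene and an alkylidene carbene, with the adjacent quaternary centre unaffected.

Step 13
Reactants: 21 terminal epoxy alkyne
Product: 23 (2S)-2-methyl-2-(prop-1-yn-1-yl)oxirane, via lithium acetylide 22 (not isolated)
Conditions: n-BuLi, THF, −78 °C; MeI, DMPU, −78 → 0 °C; kept as a titrated THF solution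
Reagents that add atoms: iodomethane, CI
Why: Deprotonation of the terminal alkyne and SN2 C-methylation of the lithium acetylide; at these temperatures the acetylide should not attack the 2,2-disubstituted epoxide.

Step 14
Reactants: 18 silylated dithiane; 23 (S)-propynyl oxirane
Product: 26 acyclic diyne (1S,4R,8S,11R,12S) with C11–OSiEt3 and C4–OSiMe3 and C6 dithiane, via lithiated dithiane 24 (not isolated), via lithium alkoxide 25 (not isolated)
Conditions: 18, t-BuLi, THF/HMPA (10:1), −78 °C; 23, −78 → −40 °C; Me3SiCl, −40 → 0 °C
Reagents that add atoms: chlorotrimethylsilane, C[Si](C)(C)Cl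
Why: Metalation of the 2-alkyl-1,3-dithiane (acyl anion equivalent) and SN2 opening of the epoxide at its unsubstituted CH2 forms C5–C6 without touching the C4 stereocentre, and the tertiary lithium alkoxide is silylated in the same flask.

Step 15
Reactants: 26 acyclic bis-silylated diyne
Product: 27 14-membered cycloalkyne (C2≡C3) as bis-silyl ether
Conditions: Mo(≡CC6H4OMe-4)(OSiPh3)3 (20 mol%), 5 Å MS, toluene, 100 °C, 2 mM
Reagents that add atoms: none
Why: Ring-closing alkyne metathesis by a molybdenum alkylidyne with silanolate ligands through metallacyclobutadienes; loss of but-2-yne (taken up by the sieves) and high dilution drive closure of the 14-membered ring, and silyl ethers, the thioacetal and the oxolane are tolerated.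

Step 16
Reactants: 27 bis-silylated cycloalkyne
Product: 28 cycloalkyne diol (1S,4R,8S,11R,12S) with C6 dithiane
Conditions: Bu4NF, THF, 0 °C → rt
Reagents that add atoms: none
Why: Fluoride-mediated desilylation removes both silyl ethers and frees the C4 hydroxyl needed to direct the reduction.

Step 17
Reactants: 28 cycloalkyne diol
Product: 30 E-allylic tertiary alcohol (diol with C6 dithiane), via alkenylaluminate 29 (not isolated)
Conditions: NaAlH2(OCH2CH2OMe)2, THF, 0 °C; aq. KNaC4H4O6, 0 °C
Reagents that add atoms: none
Why: Hydroxyl-directed trans-hydroalumination of the propargylic alcohol: the C4 alkoxyaluminium hydride delivers hydride to C3 and forms the five-membered alkenylaluminate 29, whose protonolysis with retention gives only the E-alkene; the reaction is kept cold to hold back β-elimination of the ring oxygen.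

Step 18
Reactants: 30 E-alkene diol
Product: 31 C11 acetate with C6 dithiane
Conditions: Ac2O, DMAP (cat.), Et3N, CH2Cl2, 0 °C → rt
Reagents that add atoms: acetic anhydride, CC(=O)OC(C)=O
Why: DMAP-catalysed acylation distinguishes the secondary C11 alcohol from the tertiary allylic C4 alcohol, which should not be acetylated under these mild conditions.

Step 19
Reactants: 31 acetate dithiane
Product: 32 target CNP0131678.1
Conditions: MeI, CaCO3, MeCN/H2O (9:1), 45 °C
Reagents that add atoms: water, O
Why: S-alkylative hydrolysis of the dithiane under neutral buffered conditions unmasks the C6 ketone last, so that the retro-aldol-prone β-hydroxy ketone, the acetate and the allylic alcohol meet neither acid nor base.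

**Compound list**

1 | (S)-citronellal | CC(C)=CCC[C@H](C)CC=O | starting material
2 | 2-[(2S)-2,6-dimethylhept-5-en-1-yl]-1,3-dioxolane | CC(C)=CCC[C@H](C)CC1OCCO1 | intermediate
3 | (2E,6S)-7-(1,3-dioxolan-2-yl)-2,6-dimethylhept-2-enal | O=C/C(C)=C/CC[C@H](C)CC1OCCO1 | intermediate
4 | (2E,6S)-7-(1,3-dioxolan-2-yl)-2,6-dimethylhept-2-en-1-ol | OC/C(C)=C/CC[C@H](C)CC1OCCO1 | intermediate
5 | (2E,6S)-7-(1,3-dioxolan-2-yl)-2,6-dimethylhept-2-en-1-yl methanesulfonate | CS(=O)(=O)OC/C(C)=C/CC[C@H](C)CC1OCCO1 | intermediate
6 | 2-[(2S,5E)-7-bromo-2,6-dimethylhept-5-en-1-yl]-1,3-dioxolane | BrC/C(C)=C/CC[C@H](C)CC1OCCO1 | intermediate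
7 | 3-methyl-2-butanone | CC(C)C(C)=O | starting material
8 | lithium 3-methylbut-1-en-2-olate | C=C(O[Li])C(C)C | intermediate
9 | (6E,10S)-11-(1,3-dioxolan-2-yl)-2,6,10-trimethylundec-6-en-3-one | CC(C)C(=O)CC/C(C)=C/CC[C@H](C)CC1OCCO1 | intermediate
10 | (8S,11R,12R)-epoxy ketone | CC(C)C(=O)CC[C@@]1(C)O[C@@H]1CC[C@H](C)CC2OCCO2 | intermediate
11 | (1S,8S,11R,12S)-2,7-dioxabicyclo[2.2.1]heptane ketal | CC(C)[C@]12CC[C@](C)(O1)[C@@H](CC[C@H](C)CC3OCCO3)O2 | intermediate
12 | propyne | CC#C | starting material
13 | 1-propynyllithium | CC#C[Li] | intermediate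
14 | dimethyl(1-propynyl)alane | CC#C[Al](C)C | intermediate
15 | (1S,8S,11R,12S)-2,5-cis oxolane alcohol, C6 dioxolane | CC#C[C@@]1(C(C)C)CC[C@](C)(O1)[C@H](O)CC[C@H](C)CC2OCCO2 | intermediate
16 | (3S,6R)-6-hydroxy-3-methyl-6-[(2S,5S)-2-methyl-5-(propan-2-yl)-5-(prop-1-yn-1-yl)oxolan-2-yl]hexanal | CC#C[C@@]1(C(C)C)CC[C@](C)(O1)[C@H](O)CC[C@H](C)CC=O | intermediate
17 | (1S,8S,11R,12S)-oxolane alcohol, C6 1,3-dithiane | CC#C[C@@]1(C(C)C)CC[C@](C)(O1)[C@H](O)CC[C@H](C)CC2SCCCS2 | intermediate
18 | C11 triethylsilyl ether of 17 | CC#C[C@@]1(C(C)C)CC[C@](C)(O1)[C@H](O[Si](CC)(CC)CC)CC[C@H](C)CC2SCCCS2 | intermediate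
19 | (S)-2-methylglycidol | OC[C@@]1(C)CO1 | starting material
20 | (2R)-2-methyloxirane-2-carbaldehyde | O=C[C@@]1(C)CO1 | intermediate
21 | (2S)-2-ethynyl-2-methyloxirane | C#C[C@@]1(C)CO1 | intermediate
22 | lithium acetylide of 21 | [Li]C#C[C@@]1(C)CO1 | intermediate
23 | (2S)-2-methyl-2-(prop-1-yn-1-yl)oxirane | CC#C[C@@]1(C)CO1 | intermediate
24 | 2-lithio-1,3-dithiane of 18 | CC#C[C@@]1(C(C)C)CC[C@](C)(O1)[C@H](O[Si](CC)(CC)CC)CC[C@H](C)CC2([Li])SCCCS2 | intermediate
25 | lithium C4 alkoxide of the coupled diyne | CC#C[C@@]1(C(C)C)CC[C@](C)(O1)[C@H](O[Si](CC)(CC)CC)CC[C@H](C)CC2(C[C@@](C)(O[Li])C#CC)SCCCS2 | intermediate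
26 | (1S,4R,8S,11R,12S)-acyclic diyne, C11–OSiEt3, C4–OSiMe3, C6 dithiane | CC#C[C@@]1(C(C)C)CC[C@](C)(O1)[C@H](O[Si](CC)(CC)CC)CC[C@H](C)CC2(C[C@@](C)(O[Si](C)(C)C)C#CC)SCCCS2 | intermediate
27 | 14-membered cycloalkyne, bis-silyl ether | CC[Si](CC)(CC)O[C@@H]1CC[C@H](C)CC2(SCCCS2)C[C@@](C)(O[Si](C)(C)C)C#C[C@@]3(C(C)C)CC[C@]1(C)O3 | intermediate
28 | 14-membered cycloalkyne diol, C6 dithiane | O[C@@H]1CC[C@H](C)CC2(SCCCS2)C[C@@](C)(O)C#C[C@@]3(C(C)C)CC[C@]1(C)O3 | intermediate
29 | disodium alkenylaluminate (O4–Al–C2 five-membered ring; C11 oxygen as hydridoaluminate) | COCCO[AlH-](OCCOC)O[C@@H]1CC[C@H](C)CC2(SCCCS2)C[C@@](C)(O9)/C=C(\[Al-]9(OCCOC)OCCOC)[C@@]3(C(C)C)CC[C@]1(C)O3.[Na+].[Na+] | intermediate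
30 | E-allylic tertiary alcohol, C11–OH, C6 dithiane | O[C@@H]1CC[C@H](C)CC2(SCCCS2)C[C@@](C)(O)/C=C/[C@@]3(C(C)C)CC[C@]1(C)O3 | intermediate
31 | C11 acetate, C6 dithiane | CC(=O)O[C@@H]1CC[C@H](C)CC2(SCCCS2)C[C@@](C)(O)/C=C/[C@@]3(C(C)C)CC[C@]1(C)O3 | intermediate
32 | CNP0131678.1 (1S,4R,8S,11R,12S) | CC(=O)O[C@@H]1CC[C@H](C)CC(=O)C[C@@](C)(O)/C=C/[C@@]2(C(C)C)CC[C@]1(C)O2 | target

**Step count**

Total step count: 19.
Longest linear sequence: 16 steps (steps 1–10 and 14–19, from (S)-citronellal); steps 11–13 build the epoxide fragment.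

**Three steps most likely to fail**

1. Step 7 (alkynylalane opening of the bicyclic ketal). Possible failures are:
   - loss of facial control through external attack on the oxocarbenium ion from the face opposite C11;
   - cleavage of C1–O12 instead of C1–O11;
   - proton loss from the cation to an enol ether;
   - competing opening of the C6 dioxolane.

   Fallback, known chemistry, setting out from epoxy ketone 10 and coming back at oxolane alcohol 15: 1-propynylmagnesium bromide with CeCl3 in THF at −78 °C should add to the C1 carbonyl of 10 (organocerium 1,2-addition, epoxide and acetal untouched) to give the tertiary propargylic alcohol F1 as both C1 epimers. Catalytic CSA in CH2Cl2 should then let the tertiary hydroxyl open the epoxide 5-exo at C12 with inversion (the standard epoxy alcohol to oxolane cyclisation). This would give 15 together with its C1 epimer, the 2,5-trans oxolane F2, from which 15 would be separated by chromatography. C11 and C12 are set as in the main route; only the control at C1 is given up.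

2. Step 15 (ring-closing alkyne metathesis). Both propargylic carbons (C1 and C4) are fully substituted, so formation of the crowded metallacyclobutadiene may be too slow, and the catalyst may decay or oligomerise the diyne before the ring closes.

   Fallback, setting out from silyl ether 18 and coming back at cycloalkyne diol 28; it closes the ring before C4 becomes fully substituted:
   - The lithio derivative 24 would open racemic 2-(prop-1-yn-1-yl)oxirane F3 (one step from commercial but-2-ynal and dimethylsulfonium methylide, Corey–Chaykovsky epoxidation), and the alkoxide would be trapped with Et3SiCl to give diyne F4, in which C4 is only a secondary silyl ether.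
   - Alkyne metathesis of F4 with the same molybdenum alkylidyne, now hindered at one end only, should give cycloalkyne F5.
   - Bu4NF would free diol F6, and MnO2 in CH2Cl2 would oxidise only the propargylic C4 alcohol to the macrocyclic ynone F7.
   - MeMgBr with CeCl3 at −78 °C would add to the C4 carbonyl to give 28 together with its C4 epimer F8, which would be separated. The face selectivity is left to the conformation of the macrocycle.

3. Step 17 (directed trans-hydroalumination). The alkenylaluminate carries aluminium on C2 next to the C1–O bond, so β-elimination of the ring oxygen may open the oxolane to an allene; reduction of the hindered cycloalkyne may also be slow at the low temperature needed to prevent this.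

   Fallback, setting out from diol 28 and coming back at 30: hydroxyl-directed trans-hydrostannation with [Cp*RuCl]4 (cat.) and Bu3SnH in CH2Cl2 should place tin on C3, next to the C4 hydroxyl and away from the ring oxygen, to give the alkenylstannane F9. Protodestannation with copper thiophene-2-carboxylate, Cu(O2CC4H3S) (monovalent copper), in DMF should then give 30 with the alkene geometry retained.

**Further compounds**

F1 | step 7 | tertiary propargylic alcohol from propynyl addition to 10 (both C1 epimers) | CC#CC(O)(C(C)C)CC[C@@]1(C)O[C@@H]1CC[C@H](C)CC2OCCO2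
F2 | step 7 | 2,5-trans oxolane alcohol (C1 epimer of 15) | CC#C[C@]1(C(C)C)CC[C@](C)(O1)[C@H](O)CC[C@H](C)CC2OCCO2
F3 | step 15 | racemic 2-(prop-1-yn-1-yl)oxirane | CC#CC1CO1
F4 | step 15 | acyclic diyne without the C4 methyl, C4 and C11 as triethylsilyl ethers (both C4 epimers) | CC#C[C@@]1(C(C)C)CC[C@](C)(O1)[C@H](O[Si](CC)(CC)CC)CC[C@H](C)CC2(CC(O[Si](CC)(CC)CC)C#CC)SCCCS2
F5 | step 15 | cycloalkyne without the C4 methyl, bis(triethylsilyl) ether | CC[Si](CC)(CC)O[C@@H]1CC[C@H](C)CC2(SCCCS2)CC(O[Si](CC)(CC)CC)C#C[C@@]3(C(C)C)CC[C@]1(C)O3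
F6 | step 15 | cycloalkyne diol with secondary C4–OH | O[C@@H]1CC[C@H](C)CC2(SCCCS2)CC(O)C#C[C@@]3(C(C)C)CC[C@]1(C)O3
F7 | step 15 | macrocyclic C4 ynone | O[C@@H]1CC[C@H](C)CC2(SCCCS2)CC(=O)C#C[C@@]3(C(C)C)CC[C@]1(C)O3
F8 | step 15 | C4 epimer of 28 | O[C@@H]1CC[C@H](C)CC2(SCCCS2)C[C@](C)(O)C#C[C@@]3(C(C)C)CC[C@]1(C)O3
F9 | step 17 | C3 tributylstannyl alkene from trans-hydrostannation of 28 | O[C@@H]1CC[C@H](C)CC2(SCCCS2)C[C@@](C)(O)/C(=C/[C@@]3(C(C)C)CC[C@]1(C)O3)[Sn](CCCC)(CCCC)CCCC
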